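**Retrosynthetic overview** (target numbering: C1 = C(OH)CH2OBz, C2 = C=O, C3=C4, C5 = CH(OBz), C6 = CH(OH), C7 = CH2O)
1. Endgame: C5–OBz by Mitsunobu inversion, C7–OBz by acylation, C3=C4 by dehydrogenation and C6–OH by ketone reduction lead back to bicyclic dione 12.
2. Key disconnection: C4–C5 and C1–C2 are made together by a [3+3] α,α′-annulation of the pyrrolidine enamine 8 of a 1,3-dioxan-5-one (C5–C6–C1 with C7) with acryloyl chloride 9 (C2–C3–C4).
3. Enabling feature: C5, C6 and C1 are three contiguous oxygen-bearing ring carbons, a dihydroxyacetone unit. With C6 as the ketone and O1/O5 tied in a six-membered benzylidene acetal ring, both flanking carbons are nucleophilic through enamines, the acetal carbon holds the chirality while C1 is trigonal, and the product bridgeheads C1 and C5 cannot enolise.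
4. Ring order: dioxane ring first (from 4,6-O-benzylidene-D-glucose by excision of two carbons), carbocycle second (key step, giving a 2,4-dioxabicyclo[3.3.1]nonane), dioxane ring opened last.

Key step: step 5

Remark: commercial 4,6-O-benzylidene-D-glucopyranose is an anomeric mixture with an (R)-acetal carbon; the anomeric carbon is excised in step 1, so the mixture is immaterial.

Step 1
Reactants: 1 4,6-O-benzylidene-D-glucopyranose
Product: 3 (2R,4S,5R)-4-(hydroxymethyl)-2-phenyl-1,3-dioxan-5-ol (2,4-O-benzylidene-D-erythritol), via 2,4-O-benzylidene-D-erythrose 2 (not isolated)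
Conditions: NaIO4, NaHCO3, H2O, 0 °C to rt; then NaBH4, EtOH, 0 °C
Reagents that add atoms: none
Why: Malaprade glycol cleavage excises sugar carbons 1 and 2 as formic acid and leaves aldehyde 2, which borohydride reduces in the same pot, so both ring stereocentres and the (R)-acetal carbon come unchanged from D-glucose.

Step 2
Reactants: 3 (2R,4S,5R)-4-(hydroxymethyl)-2-phenyl-1,3-dioxan-5-ol; 4 tert-butyldimethylsilyl chloride
Product: 5 (2R,4S,5R)-4-{[(tert-butyldimethylsilyl)oxy]methyl}-2-phenyl-1,3-dioxan-5-ol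
Conditions: TBSCl, imidazole, CH2Cl2, 0 °C
Reagents that add atoms: tert-butyldimethylsilyl chloride, CC(C)(C)[Si](C)(C)Cl
Why: Silylation of the primary hydroxyl should be much faster than that of the secondary ring hydroxyl (steric selectivity), and a silyl ether, unlike a benzoate, is no leaving group β to the ketone made next.

Step 3
Reactants: 5 (2R,4S,5R)-4-{[(tert-butyldimethylsilyl)oxy]methyl}-2-phenyl-1,3-dioxan-5-ol
Product: 6 (2R,4S)-4-{[(tert-butyldimethylsilyl)oxy]methyl}-2-phenyl-1,3-dioxan-5-one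
Conditions: Dess–Martin periodinane, CH2Cl2, rt
Reagents that add atoms: none
Why: Dess–Martin oxidation of the secondary alcohol should give the 1,3-dioxan-5-one under near-neutral conditions that spare the acetal and the silyl ether, with the α-substituent staying equatorial and cis to phenyl (the thermodynamic arrangement).

Step 4
Reactants: 6 (2R,4S)-4-{[(tert-butyldimethylsilyl)oxy]methyl}-2-phenyl-1,3-dioxan-5-one; 7 pyrrolidine
Product: 8 1-[(2R,4R)-4-{[(tert-butyldimethylsilyl)oxy]methyl}-2-phenyl-4H-1,3-dioxin-5-yl]pyrrolidine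
Conditions: pyrrolidine, 4 Å MS, PhMe, 60 °C; concentrate, use crude
Reagents that add atoms: pyrrolidine, C1CCNC1
Why: Condensation with a secondary amine (Stork enamine formation) should give the less substituted enamine toward the ring CH2 to avoid allylic 1,3-strain, while the acetal carbon keeps the stereochemical information.

Step 5
Reactants: 8 1-[(2R,4R)-4-{[(tert-butyldimethylsilyl)oxy]methyl}-2-phenyl-4H-1,3-dioxin-5-yl]pyrrolidine; 9 acryloyl chloride
Product: 12 (1S,3R,5R)-5-{[(tert-butyldimethylsilyl)oxy]methyl}-3-phenyl-2,4-dioxabicyclo[3.3.1]nonane-6,9-dione, via ketene-iminium chloride 10 (not isolated), via bicyclic iminium chloride 11 (not isolated)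
Conditions: acryloyl chloride (slow addition), PhMe, 80 °C; then H2O, rt
Reagents that add atoms: acryloyl chloride, C=CC(Cl)=O; water, O
Why: N-Acylation of the enamine by 9 is followed by a [3,3]-sigmatropic (aza-Claisen-type) shift that joins the enamine carbon C5 to the β-carbon C4 and leaves ketene-iminium 10; proton loss toward the substituted α′-carbon gives the tetrasubstituted enamine, whose carbon C1 adds to the ketene carbon C2 to give iminium salt 11, which water hydrolyses to 12. The closest known reaction type is the enamine–acryloyl chloride α,α′-annulation that turns cyclohexanone and heterocyclic ketone enamines into bicyclo[3.3.1]nonane-2,9-diones. The carbocycle closes in a 6-(enolendo)-exo-dig mode onto the ketene. Both new stereocentres (C5 and the quaternary C1, the two bridgeheads) are controlled by the (R)-acetal carbon: its equatorial phenyl fixes the dioxane chair, so the three-carbon bridge can only span the two axial positions on the face of the acetal hydrogen, and C1, trigonal in the enamine, is re-formed in that sense whatever its earlier configuration. The step needs regioselectivity (unsubstituted α-carbon to C4, substituted α′-carbon to the acyl carbon C2), which the preference for the less substituted enamine secures, and it needs the C7 oxygen to stay, which the silyl ether secures; a C5 epimer with an equatorial side chain cannot cyclise and should return through the enamine.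

Step 6
Reactants: 12 (1S,3R,5R)-5-{[(tert-butyldimethylsilyl)oxy]methyl}-3-phenyl-2,4-dioxabicyclo[3.3.1]nonane-6,9-dione
Product: 14 (1S,3R,5R)-5-{[(tert-butyldimethylsilyl)oxy]methyl}-3-phenyl-2,4-dioxabicyclo[3.3.1]non-7-ene-6,9-dione, via trimethylsilyl enol ether 13 (not isolated)
Conditions: TMSOTf, Et3N, CH2Cl2, 0 °C; then Pd(OAc)2, MeCN, rt
Reagents that add atoms: none
Why: Enolisation is possible only from C2 toward C3 because both α-carbons of the bridging ketone are bridgeheads, and Saegusa–Ito oxidation of silyl enol ether 13 with divalent palladium should then install C3=C4 by β-hydride elimination.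

Step 7
Reactants: 14 (1S,3R,5R)-5-{[(tert-butyldimethylsilyl)oxy]methyl}-3-phenyl-2,4-dioxabicyclo[3.3.1]non-7-ene-6,9-dione
Product: 15 (1S,3R,5S,9S)-5-{[(tert-butyldimethylsilyl)oxy]methyl}-9-hydroxy-3-phenyl-2,4-dioxabicyclo[3.3.1]non-7-en-6-one
Conditions: NaBH4, MeOH/CH2Cl2, −78 °C
Reagents that add atoms: none
Why: The bridging ketone with two α-oxygens should be far more electrophilic than the hindered conjugated ketone, and hydride should add anti to both α C–O bonds (polar Felkin–Anh control, the equatorial attack known for 1,3-dioxan-5-ones), placing the C6 hydroxyl syn to the dioxane oxygens and so cis to the C1 oxygen.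

Step 8
Reactants: 15 (1S,3R,5S,9S)-5-{[(tert-butyldimethylsilyl)oxy]methyl}-9-hydroxy-3-phenyl-2,4-dioxabicyclo[3.3.1]non-7-en-6-one
Product: 16 (4S,5S,6S)-4,5,6-trihydroxy-6-(hydroxymethyl)cyclohex-2-en-1-one
Conditions: TFA/H2O (9:1), CH2Cl2, 0 °C
Reagents that add atoms: none
Why: Aqueous acid should hydrolyse the bridging benzylidene acetal and the primary silyl ether in one operation (acetal hydrolysis and protodesilylation) without touching any stereocentre.

Step 9
Reactants: 16 (4S,5S,6S)-4,5,6-trihydroxy-6-(hydroxymethyl)cyclohex-2-en-1-one; 17 benzoyl chloride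
Product: 18 [(1S,5S,6S)-1,5,6-trihydroxy-2-oxocyclohex-3-en-1-yl]methyl benzoate
Conditions: BzCl, 2,4,6-collidine, CH2Cl2, −40 °C
Reagents that add atoms: benzoyl chloride, O=C(Cl)c1ccccc1
Why: Acylation of the primary C7 hydroxyl should be kinetically preferred over the two secondary and the tertiary hydroxyls at low temperature (steric selectivity).

Step 10
Reactants: 18 [(1S,5S,6S)-1,5,6-trihydroxy-2-oxocyclohex-3-en-1-yl]methyl benzoate; 19 benzoic acid
Product: 20 zeylenone, [(1S,5R,6S)-5-(benzoyloxy)-1,6-dihydroxy-2-oxocyclohex-3-en-1-yl]methyl benzoate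
Conditions: PPh3, DIAD, BzOH, THF, 0 °C to rt
Reagents that add atoms: benzoic acid, O=C(O)c1ccccc1
Why: In this Mitsunobu reaction the allylic secondary C5 hydroxyl should be the one activated and displaced, benzoate entering by SN2 with inversion to place C5–O trans to the C6 hydroxyl, and because both vicinal diols are cis no epoxide channel is open.

**Compound list**
1 | 4,6-O-benzylidene-D-glucopyranose ((R)-acetal, anomeric mixture) | C1O[C@@H](c2ccccc2)O[C@H]3[C@H](O)[C@@H](O)C(O)O[C@H]13 | starting material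
2 | 2,4-O-benzylidene-D-erythrose, (2R,4R,5R)-5-hydroxy-2-phenyl-1,3-dioxane-4-carbaldehyde | C1O[C@@H](c2ccccc2)O[C@@H](C=O)[C@@H]1O | intermediate (not isolated)
3 | (2R,4S,5R)-4-(hydroxymethyl)-2-phenyl-1,3-dioxan-5-ol | C1O[C@@H](c2ccccc2)O[C@@H](CO)[C@@H]1O | intermediate
4 | tert-butyldimethylsilyl chloride | CC(C)(C)[Si](C)(C)Cl | starting material
5 | (2R,4S,5R)-4-{[(tert-butyldimethylsilyl)oxy]methyl}-2-phenyl-1,3-dioxan-5-ol | C1O[C@@H](c2ccccc2)O[C@@H](CO[Si](C)(C)C(C)(C)C)[C@@H]1O | intermediate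
6 | (2R,4S)-4-{[(tert-butyldimethylsilyl)oxy]methyl}-2-phenyl-1,3-dioxan-5-one | C1O[C@@H](c2ccccc2)O[C@@H](CO[Si](C)(C)C(C)(C)C)C1=O | intermediate
7 | pyrrolidine | C1CCNC1 | starting material
8 | 1-[(2R,4R)-4-{[(tert-butyldimethylsilyl)oxy]methyl}-2-phenyl-4H-1,3-dioxin-5-yl]pyrrolidine | O1C=C(N2CCCC2)[C@H](CO[Si](C)(C)C(C)(C)C)O[C@@H]1c1ccccc1 | intermediate
9 | acryloyl chloride | C=CC(Cl)=O | starting material
10 | ketene-iminium chloride (C5 side chain CH2CH=C=O, C6 as pyrrolidinium ylidene) | O=C=CC[C@@H]1O[C@@H](c2ccccc2)O[C@@H](CO[Si](C)(C)C(C)(C)C)C1=[N+]1CCCC1.[Cl-] | intermediate (not isolated)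
11 | bicyclic iminium chloride (the 9-pyrrolidinium ylidene of 12) | O=C1CC[C@@H]2O[C@@H](c3ccccc3)O[C@@]1(CO[Si](C)(C)C(C)(C)C)C2=[N+]1CCCC1.[Cl-] | intermediate (not isolated)
12 | (1S,3R,5R)-5-{[(tert-butyldimethylsilyl)oxy]methyl}-3-phenyl-2,4-dioxabicyclo[3.3.1]nonane-6,9-dione | O=C1CC[C@@H]2O[C@@H](c3ccccc3)O[C@@]1(CO[Si](C)(C)C(C)(C)C)C2=O | intermediate
13 | trimethylsilyl enol ether of 12 (6-silyloxy-non-6-en-9-one) | C[Si](C)(C)OC1=CC[C@@H]2O[C@@H](c3ccccc3)O[C@@]1(CO[Si](C)(C)C(C)(C)C)C2=O | intermediate (not isolated)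
14 | (1S,3R,5R)-5-{[(tert-butyldimethylsilyl)oxy]methyl}-3-phenyl-2,4-dioxabicyclo[3.3.1]non-7-ene-6,9-dione | O=C1C=C[C@@H]2O[C@@H](c3ccccc3)O[C@@]1(CO[Si](C)(C)C(C)(C)C)C2=O | intermediate
15 | (1S,3R,5S,9S)-5-{[(tert-butyldimethylsilyl)oxy]methyl}-9-hydroxy-3-phenyl-2,4-dioxabicyclo[3.3.1]non-7-en-6-one | O=C1C=C[C@@H]2O[C@@H](c3ccccc3)O[C@@]1(CO[Si](C)(C)C(C)(C)C)[C@H]2O | intermediate
16 | (4S,5S,6S)-4,5,6-trihydroxy-6-(hydroxymethyl)cyclohex-2-en-1-one | O=C1C=C[C@H](O)[C@H](O)[C@@]1(O)CO | intermediate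
17 | benzoyl chloride | O=C(Cl)c1ccccc1 | starting material
18 | [(1S,5S,6S)-1,5,6-trihydroxy-2-oxocyclohex-3-en-1-yl]methyl benzoate | O=C1C=C[C@H](O)[C@H](O)[C@@]1(O)COC(=O)c1ccccc1 | intermediate
19 | benzoic acid | O=C(O)c1ccccc1 | starting material
20 | zeylenone, [(1S,5R,6S)-5-(benzoyloxy)-1,6-dihydroxy-2-oxocyclohex-3-en-1-yl]methyl benzoate | O=C(OC[C@@]1(O)C(=O)C=C[C@@H](OC(=O)c2ccccc2)[C@@H]1O)c1ccccc1 | target

Total step count: 10
Longest linear sequence: 10 steps (1 to 20)

**Steps most likely to fail**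

Step 5. The second ring closure may fail, because a tetrasubstituted, oxygen-bearing enamine carbon must be acylated to a bridgehead quaternary centre, and O-acylation or ketene oligomerisation may compete. The fallback splits the annulation into known operations at the aldehyde oxidation level. It sets out from enamine 8: Stork–Michael addition to acrolein (MeCN, 0 °C) and aqueous hydrolysis should give 3-[(2R,4R,6S)-6-{[(tert-butyldimethylsilyl)oxy]methyl}-5-oxo-2-phenyl-1,3-dioxan-4-yl]propanal F1. An intramolecular aldol through the more substituted enamine or enol (pyrrolidinium acetate, THF) should then close C1–C2 to (1S,3R,5R)-5-{[(tert-butyldimethylsilyl)oxy]methyl}-6-hydroxy-3-phenyl-2,4-dioxabicyclo[3.3.1]nonan-9-one F2 (carbinol epimers). Dess–Martin oxidation of F2 comes back to the route at 12.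

Step 10. Site selectivity in the Mitsunobu activation may be poor (the C6 hydroxyl competing with C5, or a cyclic dioxaphosphorane of the cis-5,6-diol opening at the wrong carbon), and the activated allylic alcohol may eliminate. The fallback masks the C6 hydroxyl before the acetal is opened and sets out from 15. TIPSOTf and 2,6-lutidine should give (1S,3R,5S,9S)-5-{[(tert-butyldimethylsilyl)oxy]methyl}-3-phenyl-9-[(triisopropylsilyl)oxy]-2,4-dioxabicyclo[3.3.1]non-7-en-6-one F3. Aqueous TFA then removes the acetal and the primary silyl ether to give (4S,5S,6S)-4,6-dihydroxy-6-(hydroxymethyl)-5-[(triisopropylsilyl)oxy]cyclohex-2-en-1-one F4. BzCl and collidine acylate the primary hydroxyl to [(1S,5S,6S)-1,5-dihydroxy-2-oxo-6-[(triisopropylsilyl)oxy]cyclohex-3-en-1-yl]methyl benzoate F5. The Mitsunobu reaction with benzoic acid now has only the C5 hydroxyl to invert and should give [(1S,5R,6S)-5-(benzoyloxy)-1-hydroxy-2-oxo-6-[(triisopropylsilyl)oxy]cyclohex-3-en-1-yl]methyl benzoate F6. HF·pyridine removes the silyl ether and comes back to the route at 20.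

Step 7. Chemoselectivity may be lost, with hydride attacking the enone carbonyl or adding in conjugate fashion alongside the bridging ketone. The fallback makes over-reduction the plan and sets out from 14. Luche reduction (NaBH4, CeCl3·7H2O, MeOH) of both carbonyl groups should give (1S,3R,5R,9S)-5-{[(tert-butyldimethylsilyl)oxy]methyl}-3-phenyl-2,4-dioxabicyclo[3.3.1]non-7-ene-6,9-diol F7 (either configuration at the allylic carbinol). MnO2 then re-oxidises only the allylic carbinol and comes back to the route at 15.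

**Further compounds**
F1 | step 5 | 3-[(2R,4R,6S)-6-{[(tert-butyldimethylsilyl)oxy]methyl}-5-oxo-2-phenyl-1,3-dioxan-4-yl]propanal | O=CCC[C@H]1O[C@@H](c2ccccc2)O[C@@H](CO[Si](C)(C)C(C)(C)C)C1=O
F2 | step 5 | (1S,3R,5R)-5-{[(tert-butyldimethylsilyl)oxy]methyl}-6-hydroxy-3-phenyl-2,4-dioxabicyclo[3.3.1]nonan-9-one | OC1CC[C@@H]2O[C@@H](c3ccccc3)O[C@@]1(CO[Si](C)(C)C(C)(C)C)C2=O
F3 | step 10 | (1S,3R,5S,9S)-5-{[(tert-butyldimethylsilyl)oxy]methyl}-3-phenyl-9-[(triisopropylsilyl)oxy]-2,4-dioxabicyclo[3.3.1]non-7-en-6-one | O=C1C=C[C@@H]2O[C@@H](c3ccccc3)O[C@@]1(CO[Si](C)(C)C(C)(C)C)[C@H]2O[Si](C(C)C)(C(C)C)C(C)C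
F4 | step 10 | (4S,5S,6S)-4,6-dihydroxy-6-(hydroxymethyl)-5-[(triisopropylsilyl)oxy]cyclohex-2-en-1-one | O=C1C=C[C@H](O)[C@H](O[Si](C(C)C)(C(C)C)C(C)C)[C@@]1(O)CO
F5 | step 10 | [(1S,5S,6S)-1,5-dihydroxy-2-oxo-6-[(triisopropylsilyl)oxy]cyclohex-3-en-1-yl]methyl benzoate | O=C1C=C[C@H](O)[C@H](O[Si](C(C)C)(C(C)C)C(C)C)[C@@]1(O)COC(=O)c1ccccc1
F6 | step 10 | [(1S,5R,6S)-5-(benzoyloxy)-1-hydroxy-2-oxo-6-[(triisopropylsilyl)oxy]cyclohex-3-en-1-yl]methyl benzoate | O=C1C=C[C@@H](OC(=O)c2ccccc2)[C@H](O[Si](C(C)C)(C(C)C)C(C)C)[C@@]1(O)COC(=O)c1ccccc1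
F7 | step 7 | (1S,3R,5R,9S)-5-{[(tert-butyldimethylsilyl)oxy]methyl}-3-phenyl-2,4-dioxabicyclo[3.3.1]non-7-ene-6,9-diol | OC1C=C[C@@H]2O[C@@H](c3ccccc3)O[C@@]1(CO[Si](C)(C)C(C)(C)C)[C@H]2O
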